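**Retrosynthetic overview**
1. The route rests on the tetrasubstituted C3=C4 alkene of the furan-2(5H)-one ring. C2 (lactone C=O) and C5 (the carbon bearing =CBr2) sit cis on it, with Br on C4 and the carbinol chain on C3. This is the C4–C3 edge of a 2-formyl-3-bromo-4-alkylfuran with its C5 and C2 still attached.
2. Lactone bond O1–C5 is cut first. A 5-exo-dig bromolactonisation of a 5-bromo-enynoic acid (carboxyl cis to alkynyl) closes the ring and supplies the second bromine of =CBr2.
3. The cis-enyne comes from fragmentation of a 2-furylcarbene. Furan O1–C2 is cleaved, the formyl carbon from DMF becomes the alkyne terminus, and furan C5 becomes CHO and later CO2H.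
4. The furan is dressed from 3,4-dibromofuran by Br–Li exchange/Weinreb acylation, CBS reduction (sets R), silylation, and LDA/DMF formylation next to C–Br.
5. Ring order: the bought furan is carried to step 5 and opened in step 6. The butenolide, the only ring of the target, is closed in step 9, and desilylation comes last.

Key step: step 6

Remark: in 17, 18 and 19 the formyl/carboxyl group is cis to the alkynyl group and Br is cis to the side chain. Because Br outranks the alkynyl carbon, the CIP descriptor of this alkene is E. The target carbinol centre is R (O > ring C3 > propyl > H).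

**Step 1**
Reactants: 1 3,4-dibromofuran; 2 N-methoxy-N-methylbutanamide
Product: 5 1-(4-bromofuran-3-yl)butan-1-one, via 4-bromofuran-3-yllithium 3 (not isolated), via lithium Weinreb adduct 4 (not isolated)
Conditions: n-BuLi (1.0 equiv), Et2O, −78 °C; then 2, −78 → −20 °C; 1 M aq HCl
Reagents that add atoms: N-methoxy-N-methylbutanamide 2, CCCC(=O)N(C)OC
Why: Bromine–lithium exchange at one of the two equivalent C–Br bonds outruns furan deprotonation at −78 °C, and the Weinreb ketone synthesis halts at chelate 4, so no tertiary alcohol should form.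

**Step 2**
Reactants: 5 1-(4-bromofuran-3-yl)butan-1-one
Product: 6 (1R)-1-(4-bromofuran-3-yl)butan-1-ol
Conditions: (S)-Me-CBS [(S)-1-methyl-3,3-diphenyltetrahydro-1H,3H-pyrrolo[1,2-c][1,3,2]oxazaborole] (10 mol %), BH3·SMe2 (1.0 equiv), THF, −20 °C; MeOH
Reagents that add atoms: none
Why: In this Corey–Bakshi–Shibata reduction the ketone binds the catalyst boron with the larger bromofuryl group turned away, so the (S)-catalyst should deliver hydride to the Si face and set the R carbinol, as in the aryl n-alkyl ketone series.

**Step 3**
Reactants: 6 (1R)-1-(4-bromofuran-3-yl)butan-1-ol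
Product: 7 (R)-3-bromo-4-[1-(tert-butyldimethylsilyloxy)butyl]furan
Conditions: TBSCl, imidazole, DMAP (cat.), CH2Cl2, rt
Reagents that add atoms: TBSCl, CC(C)(C)[Si](C)(C)Cl
Why: Imidazole-promoted silyl ether formation reacts at oxygen only, so the C–O bond and the R configuration stay intact and the OH is masked for the lithiation, carbene and Br+ steps.

**Step 4**
Reactants: 7 (R)-3-bromo-4-[1-(tert-butyldimethylsilyloxy)butyl]furan; 8 N,N-dimethylformamide
Product: 11 (R)-3-bromo-4-[1-(tert-butyldimethylsilyloxy)butyl]furan-2-carbaldehyde, via 2-lithiofuran 9 (not isolated), via lithium aminoalkoxide 10 (not isolated)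
Conditions: LDA (LiN(i-Pr)2, 1.1 equiv), THF, −78 °C; then 8, −78 → −40 °C; AcOH, then H2O
Reagents that add atoms: N,N-dimethylformamide 8, CN(C)C=O
Why: This is the known α-lithiation of a 3-bromofuran followed by Bouveault-type formylation; C2–H is acidified by the adjacent C–Br and unhindered, C5–H is shielded by the bulky silyloxyalkyl group, and an amide base does not trigger Br–Li exchange.

**Step 5**
Reactants: 11 (R)-3-bromo-4-[1-(tert-butyldimethylsilyloxy)butyl]furan-2-carbaldehyde; 12 p-toluenesulfonyl hydrazide
Product: 13 (E)-N-tosylhydrazone of 11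
Conditions: 12 (1.05 equiv), MeOH, rt
Reagents that add atoms: p-toluenesulfonyl hydrazide 12, Cc1ccc(S(=O)(=O)NN)cc1
Why: Hydrazone condensation of an electron-poor furfural needs no added acid and should give the E isomer without touching the TBS ether or the C–Br bond.

**Step 6**
Reactants: 13 (E)-N-tosylhydrazone of 11
Product: 17 (2E)-3-bromo-2-[(1R)-1-(tert-butyldimethylsilyloxy)butyl]pent-2-en-4-ynal, via tosylhydrazone sodium salt 14 (not isolated), via 2-furyldiazomethane 15 (not isolated), via singlet 2-furylcarbene 16 (not isolated)
Conditions: NaH (0.98 equiv), THF, 0 °C → rt; evaporate and dry in vacuo; neat salt as a thin layer, 0.01–0.05 mbar, bath 90 → 150 °C, short path, receiver −78 °C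
Reagents that add atoms: none
Why: This is a Bamford–Stevens reaction under aprotic conditions: on heating, dry salt 14 expels p-toluenesulfinate to give 2-furyldiazomethane 15, which loses N2 to give singlet 2-furylcarbene 16. The carbene should not persist, because in a concerted fragmentation the furan O1–C2 bond breaks while C2 and the former formyl carbon become the C≡C–H unit, C5–O1 becomes the aldehyde C=O, and the furan C3–C4 bond remains as the tetrasubstituted alkene of 17. The closest known reaction type is the thermolysis of furfural tosylhydrazone sodium salts, which gives cis-pent-2-en-4-ynals by the same ring opening; only the substituents (Br at C3, silyloxyalkyl at C4) differ here. No ring is closed and no stereocentre is created: the furan is opened and the R carbinol carbon is a spectator. The selectivity needed is geometric (formyl cis to ethynyl, Br cis to the side chain), and it is secured because both termini were tied through O1 in the planar five-membered ring, while the carbene carbon has no neighbouring sp3 C–H for a competing 1,2-shift. Thermolysis of the neat salt under high vacuum should let 17 leave the hot zone and condense cold, away from the nucleophilic sulfinate and from undecomposed diazo compound.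

**Step 7**
Reactants: 17 (2E)-3-bromo-2-[(1R)-1-(tert-butyldimethylsilyloxy)butyl]pent-2-en-4-ynal
Product: 18 (2E)-3,5-dibromo-2-[(1R)-1-(tert-butyldimethylsilyloxy)butyl]pent-2-en-4-ynal
Conditions: NBS (1.1 equiv), AgNO3 (10 mol %), acetone, rt, dark
Reagents that add atoms: NBS, O=C1CCC(=O)N1Br
Why: Silver-catalysed electrophilic bromination of a terminal alkyne proceeds through the silver acetylide and tolerates aldehydes (ortho-ethynylbenzaldehydes behave this way), and it is placed before the oxidation because a free cis-enynoic acid would lactonise under AgNO3.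

**Step 8**
Reactants: 18 (2E)-3,5-dibromo-2-[(1R)-1-(tert-butyldimethylsilyloxy)butyl]pent-2-en-4-ynal
Product: 19 (2E)-3,5-dibromo-2-[(1R)-1-(tert-butyldimethylsilyloxy)butyl]pent-2-en-4-ynoic acid
Conditions: NaClO2, NaH2PO4, 2-methyl-2-butene, t-BuOH–H2O, 0 °C → rt
Reagents that add atoms: sodium chlorite, [Na+].[O-]Cl=O
Why: The Pinnick oxidation is selective for CHO, works on hindered enals without moving the alkene geometry, and spares the bromoalkyne and TBS ether at about pH 4 because 2-methyl-2-butene scavenges HOCl.

**Step 9**
Reactants: 19 (2E)-3,5-dibromo-2-[(1R)-1-(tert-butyldimethylsilyloxy)butyl]pent-2-en-4-ynoic acid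
Product: 20 (R)-4-bromo-3-[1-(tert-butyldimethylsilyloxy)butyl]-5-(dibromomethylidene)furan-2(5H)-one
Conditions: NBS (1.1 equiv), NaHCO3, MeCN, 0 °C → rt, dark
Reagents that add atoms: NBS, O=C1CCC(=O)N1Br
Why: Proposed new method: NBS should transfer Br+ to the C≡C–Br unit of the bicarbonate-buffered acid, and the cis-held carboxyl oxygen should open the bromirenium ion anti at the internal alkyne carbon (5-exo-dig), making the lactone O1–C5 bond and leaving two bromines on the terminal carbon; attack at the internal carbon is expected because additions to 1-bromoalkynes place the electrophile on the bromine-bearing carbon and the oxygen nucleophile on the other one (hydration to α-bromoketones, oxybromination to α,α-dibromoketones); the closest known reaction types are NBS/bicarbonate bromo-enol-lactonisation of alkynoic acids, halolactonisation of cis-2-en-4-ynoic acids and AgNO3-catalysed 5-exo lactonisation of ω-bromoalkynoic acids, none of which combines a Br+ source with a bromine-capped enynoic acid; no stereocentre forms and =CBr2 has no geometry.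

**Step 10**
Reactants: 20 (R)-4-bromo-3-[1-(tert-butyldimethylsilyloxy)butyl]-5-(dibromomethylidene)furan-2(5H)-one
Product: 21 (R)-4-bromo-5-(dibromomethylidene)-3-(1-hydroxybutyl)furan-2(5H)-one (target)
Conditions: HF·pyridine, THF, polyethylene vessel, 0 °C → rt
Reagents that add atoms: none
Why: Acidic fluoride desilylation cleaves only the Si–O bond, so the R configuration is retained, and it avoids basic fluoride, which would attack the electrophilic bromo-ylidene butenolide.

**Compound list**
1 | 3,4-dibromofuran | Brc1cocc1Br | starting material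
2 | N-methoxy-N-methylbutanamide | CCCC(=O)N(C)OC | starting material
3 | 4-bromofuran-3-yllithium (not isolated) | [Li]c1cocc1Br | intermediate
4 | lithium Weinreb adduct of 3 and 2 (not isolated) | CCCC([O-])(N(C)OC)c1cocc1Br.[Li+] | intermediate
5 | 1-(4-bromofuran-3-yl)butan-1-one | CCCC(=O)c1cocc1Br | intermediate
6 | (1R)-1-(4-bromofuran-3-yl)butan-1-ol | CCC[C@@H](O)c1cocc1Br | intermediate
7 | (R)-3-bromo-4-[1-(tert-butyldimethylsilyloxy)butyl]furan | CCC[C@@H](O[Si](C)(C)C(C)(C)C)c1cocc1Br | intermediate
8 | N,N-dimethylformamide | CN(C)C=O | starting material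
9 | 2-lithio derivative of 7 (not isolated) | CCC[C@@H](O[Si](C)(C)C(C)(C)C)c1coc([Li])c1Br | intermediate
10 | lithium α-(dimethylamino)alkoxide from 9 and 8 (not isolated) | CCC[C@@H](O[Si](C)(C)C(C)(C)C)c1coc(C([O-])N(C)C)c1Br.[Li+] | intermediate
11 | (R)-3-bromo-4-[1-(tert-butyldimethylsilyloxy)butyl]furan-2-carbaldehyde | CCC[C@@H](O[Si](C)(C)C(C)(C)C)c1coc(C=O)c1Br | intermediate
12 | p-toluenesulfonyl hydrazide | Cc1ccc(S(=O)(=O)NN)cc1 | starting material
13 | (E)-N-tosylhydrazone of 11 | CCC[C@@H](O[Si](C)(C)C(C)(C)C)c1coc(/C=N/NS(=O)(=O)c2ccc(C)cc2)c1Br | intermediate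
14 | sodium salt of 13 (not isolated) | CCC[C@@H](O[Si](C)(C)C(C)(C)C)c1coc(/C=N/[N-]S(=O)(=O)c2ccc(C)cc2)c1Br.[Na+] | intermediate
15 | (R)-3-bromo-4-[1-(tert-butyldimethylsilyloxy)butyl]-2-(diazomethyl)furan (not isolated) | CCC[C@@H](O[Si](C)(C)C(C)(C)C)c1coc(C=[N+]=[N-])c1Br | intermediate
16 | corresponding singlet 2-furylcarbene (not isolated) | CCC[C@@H](O[Si](C)(C)C(C)(C)C)c1coc([CH])c1Br | intermediate
17 | (2E)-3-bromo-2-[(1R)-1-(tert-butyldimethylsilyloxy)butyl]pent-2-en-4-ynal (CHO cis to ethynyl) | CCC[C@@H](O[Si](C)(C)C(C)(C)C)/C(C=O)=C(\Br)C#C | intermediate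
18 | (2E)-3,5-dibromo-2-[(1R)-1-(tert-butyldimethylsilyloxy)butyl]pent-2-en-4-ynal | CCC[C@@H](O[Si](C)(C)C(C)(C)C)/C(C=O)=C(\Br)C#CBr | intermediate
19 | (2E)-3,5-dibromo-2-[(1R)-1-(tert-butyldimethylsilyloxy)butyl]pent-2-en-4-ynoic acid | CCC[C@@H](O[Si](C)(C)C(C)(C)C)/C(C(=O)O)=C(\Br)C#CBr | intermediate
20 | (R)-4-bromo-3-[1-(tert-butyldimethylsilyloxy)butyl]-5-(dibromomethylidene)furan-2(5H)-one | CCC[C@@H](O[Si](C)(C)C(C)(C)C)C1=C(Br)C(=C(Br)Br)OC1=O | intermediate
21 | (R)-4-bromo-5-(dibromomethylidene)-3-(1-hydroxybutyl)furan-2(5H)-one, CNP0138117.1 | CCC[C@@H](O)C1=C(Br)C(=C(Br)Br)OC1=O | target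

**Total step count:** 10. **Longest linear sequence:** 10 steps, from 3,4-dibromofuran.

**Steps most likely to fail**

First, step 9 (the labelled step). Br+ transfer to an alkyne that is conjugated to an electron-poor bromoacrylate may be slow. The ring may also close through the distal alkyne carbon (6-endo) instead of the internal one. The fallback uses known chemistry, sets out from 19 and returns at 20.
- AgNO3 (10 mol %) in acetone should cycloisomerise 19 by 5-exo-dig anti oxymetalation and protodemetalation. This mode is established both for cis-enynoic acids and for ω-bromoalkynoic acids. It gives (Z)-4-bromo-5-(bromomethylidene)-3-[(1R)-1-(tert-butyldimethylsilyloxy)butyl]furan-2(5H)-one F1.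
- Br2 in CH2Cl2 should add across the exocyclic alkene to give 4,5-dibromo-5-(dibromomethyl)-3-[(1R)-1-(tert-butyldimethylsilyloxy)butyl]furan-2(5H)-one F2.
- Et3N should then remove HBr and regenerate the exocyclic alkene as =CBr2, which is 20. This addition–dehydrobromination is the standard way to raise the bromine count of 5-ylidene furanones.

Second, step 6. The released sulfinate may add to the β-bromo-enal and displace bromide before the rather heavy product leaves the hot zone. The diazo compound may be consumed bimolecularly as azine, and prolonged heating may erode the alkene geometry. The fallback sets out from 11 and returns at 17, and it generates the diazo compound oxidatively so that no sulfinate is ever present.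
- Excess hydrazine hydrate in EtOH should give the free (E)-hydrazone of 11 F3.
- MnO2 in CH2Cl2 at 0 °C should oxidise F3 to diazo compound 15.
- In dilute solution, 15 should lose N2 on gentle warming (about 40 °C) or under visible light and open through carbene 16 to 17.

Third, step 7. Monovalent silver may activate the alkyne as a π-acid, with the cis carbonyl oxygen participating and re-closing toward furan-type carbenoid chemistry. The sensitive β-bromo-enynal may also decompose during the reaction. The fallback avoids silver and the bromoalkyne altogether, sets out from 17 and returns at 20.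
- Pinnick oxidation of 17 should give (2E)-3-bromo-2-[(1R)-1-(tert-butyldimethylsilyloxy)butyl]pent-2-en-4-ynoic acid F4.
- NBS/NaHCO3 bromolactonisation of this terminal alkyne (Markovnikov, 5-exo-dig, anti) should give (E)-4-bromo-5-(bromomethylidene)-3-[(1R)-1-(tert-butyldimethylsilyloxy)butyl]furan-2(5H)-one F5.
- Br2 addition to F5 gives the same tribromide F2 as above, and Et3N converts it into 20.

**Further compounds**
F1 | step 9 | (Z)-4-bromo-5-(bromomethylidene)-3-[(1R)-1-(tert-butyldimethylsilyloxy)butyl]furan-2(5H)-one | CCC[C@@H](O[Si](C)(C)C(C)(C)C)C1=C(Br)/C(=C/Br)OC1=O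
F2 | step 9 | 4,5-dibromo-5-(dibromomethyl)-3-[(1R)-1-(tert-butyldimethylsilyloxy)butyl]furan-2(5H)-one (both C5 epimers) | CCC[C@@H](O[Si](C)(C)C(C)(C)C)C1=C(Br)C(Br)(C(Br)Br)OC1=O
F3 | step 6 | (E)-hydrazone of 11 | CCC[C@@H](O[Si](C)(C)C(C)(C)C)c1coc(/C=N/N)c1Br
F4 | step 7 | (2E)-3-bromo-2-[(1R)-1-(tert-butyldimethylsilyloxy)butyl]pent-2-en-4-ynoic acid | CCC[C@@H](O[Si](C)(C)C(C)(C)C)/C(C(=O)O)=C(\Br)C#C
F5 | step 7 | (E)-4-bromo-5-(bromomethylidene)-3-[(1R)-1-(tert-butyldimethylsilyloxy)butyl]furan-2(5H)-one | CCC[C@@H](O[Si](C)(C)C(C)(C)C)C1=C(Br)/C(=C\Br)OC1=O
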